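Ring B of the target carries three adjacent oxygens (O3′, O4′, O5′), of which only O3′ is esterified. The route therefore assembles ring B instead of buying it: a [4+2] cycloaddition of 3,4-bis(benzyloxy)furan with a terminal ynone creates C1′–C6′ and C2′–C3′, and acid opening of the oxygen bridge aromatises the ring. This delivers O4′ and O5′ as benzyl ethers and O3′ as the sole free phenol in one operation. The ynone precursor already contains ring A (O1 as MOM ether, O5/O7 as benzyl ethers), C4, the C3 stereocenter as a silyl ether and the C2 carbonyl. Galloylation, Felkin–Anh reduction and an invertive Mitsunobu closure of ring C finish the synthesis.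

Key step: step 10

Remark: flavan numbering (O1, C2, C3, C4, primed atoms for ring B) is used for all open-chain intermediates, and compounds 7, 9 and 18 are assumed to be purchasable.

Step 1
Reactants: 1 dimethyl diglycolate; 2 dimethyl oxalate
Product: 3 dimethyl 3,4-dihydroxyfuran-2,5-dicarboxylate
Conditions: NaOMe, MeOH, reflux; then aq. HCl
Reagents that add atoms: none
Why: A base-mediated double Claisen (Hinsberg-type) condensation between the two activated methylene groups of 1 and the two ester carbonyls of 2 closes the furan ring, and tautomerisation to the aromatic 3,4-dihydroxyfuran should drive it to completion.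

Step 2
Reactants: 3 dimethyl 3,4-dihydroxyfuran-2,5-dicarboxylate
Product: 4 dimethyl 3,4-bis(benzyloxy)furan-2,5-dicarboxylate
Conditions: BnBr, K2CO3, DMF, 60 °C
Reagents that add atoms: benzyl bromide, BrCc1ccccc1
Why: A Williamson ether synthesis on the two acidic enolic hydroxyls with carbonate base should benzylate both oxygens without touching the esters.

Step 3
Reactants: 4 dimethyl 3,4-bis(benzyloxy)furan-2,5-dicarboxylate
Product: 5 3,4-bis(benzyloxy)furan-2,5-dicarboxylic acid
Conditions: NaOH, H2O/EtOH, reflux; then aq. HCl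
Reagents that add atoms: sodium hydroxide, [Na+].[OH-]
Why: Ordinary ester saponification followed by acidification should free both carboxylic acids while the benzyl ethers stay inert to aqueous base.

Step 4
Reactants: 5 3,4-bis(benzyloxy)furan-2,5-dicarboxylic acid
Product: 6 3,4-bis(benzyloxy)furan
Conditions: Cu powder, quinoline, 200 °C
Reagents that add atoms: none
Why: Copper-mediated thermal protodecarboxylation of furan-2-carboxylic acids in quinoline is the classical way to strip both carboxyl groups from 3,4-dialkoxyfuran-2,5-dicarboxylic acids.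

Step 5
Reactants: 7 3,5-bis(benzyloxy)phenol
Product: 8 1,3-bis(benzyloxy)-5-(methoxymethoxy)benzene
Conditions: MOMCl, i-Pr2NEt, CH2Cl2, 0 °C → rt
Reagents that add atoms: chloromethyl methyl ether, COCCl
Why: O-Alkylation of the single phenol with MOMCl under amine base (acetal protection) installs a group that is orthogonal to the benzyl ethers and directs the next metalation.

Step 6
Reactants: 8 1,3-bis(benzyloxy)-5-(methoxymethoxy)benzene; 9 methyl (S)-glycidate [methyl (2S)-oxirane-2-carboxylate]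
Product: 12 methyl (2S)-3-[2,4-bis(benzyloxy)-6-(methoxymethoxy)phenyl]-2-hydroxypropanoate, via aryllithium 10 (not isolated), via arylmagnesium bromide 11 (not isolated)
Conditions: n-BuLi, THF, 0 °C; MgBr2·OEt2, −20 °C; CuI (10 mol%), then 9, −40 → −20 °C; aq. NH4Cl
Reagents that add atoms: none
Why: Directed ortho-metalation should take place at one of the two equivalent positions flanked by OMOM and OBn because the chelating acetal is the stronger director, transmetalation to magnesium makes the aryl metal compatible with the ester, and CuI-catalysed SN2 opening of the glycidate at its unsubstituted CH2 forms the ring A–C4 bond while the stereocenter of 9 (the future C3, S) is not touched.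

Step 7
Reactants: 12 methyl (2S)-3-[2,4-bis(benzyloxy)-6-(methoxymethoxy)phenyl]-2-hydroxypropanoate
Product: 13 methyl (2S)-3-[2,4-bis(benzyloxy)-6-(methoxymethoxy)phenyl]-2-[(tert-butyldimethylsilyl)oxy]propanoate
Conditions: TBSCl, imidazole, DMF, rt
Reagents that add atoms: tert-butyldimethylsilyl chloride, CC(C)(C)[Si](C)(C)Cl
Why: Standard silylation of the secondary alcohol gives a bulky, non-chelating ether that later steers the ketone reduction.

Step 8
Reactants: 13 methyl (2S)-3-[2,4-bis(benzyloxy)-6-(methoxymethoxy)phenyl]-2-[(tert-butyldimethylsilyl)oxy]propanoate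
Product: 14 (2S)-3-[2,4-bis(benzyloxy)-6-(methoxymethoxy)phenyl]-2-[(tert-butyldimethylsilyl)oxy]-N-methoxy-N-methylpropanamide
Conditions: MeNH(OMe)·HCl, i-PrMgCl, THF, −20 → 0 °C
Reagents that add atoms: N,O-dimethylhydroxylamine hydrochloride, CNOC.Cl
Why: Weinreb amidation of the ester by the chloromagnesium amide of N,O-dimethylhydroxylamine is a direct acyl substitution that should not epimerise the adjacent silyloxy center.

Step 9
Reactants: 14 (2S)-3-[2,4-bis(benzyloxy)-6-(methoxymethoxy)phenyl]-2-[(tert-butyldimethylsilyl)oxy]-N-methoxy-N-methylpropanamide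
Product: 15 (4S)-5-[2,4-bis(benzyloxy)-6-(methoxymethoxy)phenyl]-4-[(tert-butyldimethylsilyl)oxy]pent-1-yn-3-one
Conditions: HC≡CMgBr, THF, 0 °C; inverse quench into cold 1 M aq. NaHSO4
Reagents that add atoms: ethynylmagnesium bromide, C#C[Mg]Br
Why: In this Weinreb ketone synthesis the alkynyl Grignard reagent adds once to give a stable magnesium chelate that collapses to the terminal ynone only on the acidic inverse quench, which also protonates the released amine so that it cannot add to the ynone.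

Step 10
Reactants: 15 (4S)-5-[2,4-bis(benzyloxy)-6-(methoxymethoxy)phenyl]-4-[(tert-butyldimethylsilyl)oxy]pent-1-yn-3-one; 6 3,4-bis(benzyloxy)furan
Product: 17 (2S)-3-[2,4-bis(benzyloxy)-6-(methoxymethoxy)phenyl]-1-[3,4-bis(benzyloxy)-5-hydroxyphenyl]-2-[(tert-butyldimethylsilyl)oxy]propan-1-one, via 7-oxanorbornadiene cycloadduct 16 (not isolated)
Conditions: toluene, 60 °C; then CSA (10 mol%), CH2Cl2, 0 °C → rt
Reagents that add atoms: none
Why: A normal-electron-demand [4+2] cycloaddition of the electron-rich dialkoxyfuran across the acyl-activated terminal alkyne forms C1′–C6′ and C2′–C3′ and gives 16; protonation of the bridge oxygen then cleaves the C6′–O bond to a pentadienyl cation with charge on C6′, C4′ (stabilised by its benzyloxy group) and C2′, and loss of the C3′ proton aromatises ring B with the former furan oxygen kept as O3′–H. The closest known reaction type is the furan–alkyne Diels–Alder reaction followed by acid-induced isomerisation of the 7-oxanorbornadiene to a phenol. Ring B is closed by the concerted intermolecular cycloaddition itself, both new sigma bonds forming suprafacially on diene and dienophile, and the only ring then opened is the oxygen bridge. No stereocenter is created in the product: the two bridgehead centers of 16 are transient and vanish on aromatisation, and the C3 center should not enolise under neutral heating or catalytic acid in an aprotic solvent. The symmetric furan removes any regiochemical question in the cycloaddition, so the selectivity needed is the direction of bridge opening, and the C1′ acyl group secures it because cleavage of the C3′–O bond instead would place positive charge on the acyl-bearing carbon. The aprotic, catalytic acid should leave the aromatic MOM acetal and the TBS ether in place, so that O3′–H is the only free hydroxyl of 17.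

Step 11
Reactants: 17 (2S)-3-[2,4-bis(benzyloxy)-6-(methoxymethoxy)phenyl]-1-[3,4-bis(benzyloxy)-5-hydroxyphenyl]-2-[(tert-butyldimethylsilyl)oxy]propan-1-one; 18 3,4,5-tris(benzyloxy)benzoic acid
Product: 19 2,3-bis(benzyloxy)-5-{(2S)-3-[2,4-bis(benzyloxy)-6-(methoxymethoxy)phenyl]-2-[(tert-butyldimethylsilyl)oxy]propanoyl}phenyl 3,4,5-tris(benzyloxy)benzoate
Conditions: EDC·HCl, DMAP, CH2Cl2, rt
Reagents that add atoms: none
Why: Steglich esterification (carbodiimide activation with DMAP acyl transfer) acylates the only hydroxyl group present, O3′–H, so no selectivity question arises.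

Step 12
Reactants: 19 2,3-bis(benzyloxy)-5-{(2S)-3-[2,4-bis(benzyloxy)-6-(methoxymethoxy)phenyl]-2-[(tert-butyldimethylsilyl)oxy]propanoyl}phenyl 3,4,5-tris(benzyloxy)benzoate
Product: 20 2,3-bis(benzyloxy)-5-{(1S,2S)-3-[2,4-bis(benzyloxy)-6-(methoxymethoxy)phenyl]-2-[(tert-butyldimethylsilyl)oxy]-1-hydroxypropyl}phenyl 3,4,5-tris(benzyloxy)benzoate
Conditions: LiBH(s-Bu)3, THF, −78 °C; AcOH, −78 °C
Reagents that add atoms: none
Why: In this Felkin–Anh (polar) 1,2-reduction the bulky, non-chelating borohydride attacks the aryl ketone anti to the C3–OSi bond, which should set C2 as S (2,3-syn), and the low temperature with an acetic acid quench spares the aryl ester and prevents silyl migration in the alkoxide.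

Step 13
Reactants: 20 2,3-bis(benzyloxy)-5-{(1S,2S)-3-[2,4-bis(benzyloxy)-6-(methoxymethoxy)phenyl]-2-[(tert-butyldimethylsilyl)oxy]-1-hydroxypropyl}phenyl 3,4,5-tris(benzyloxy)benzoate
Product: 22 2,3-bis(benzyloxy)-5-{(1S,2S)-3-[2,4-bis(benzyloxy)-6-hydroxyphenyl]-2-[(tert-butyldimethylsilyl)oxy]-1-hydroxypropyl}phenyl 3,4,5-tris(benzyloxy)benzoate, via bis(trimethylsilyl) ether 21 (not isolated)
Conditions: TMSOTf, 2,2′-bipyridyl, CH2Cl2, 0 °C → rt; then H2O, citric acid, THF, rt
Reagents that add atoms: none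
Why: Silyl triflate–bipyridyl cleavage of an aromatic MOM ether proceeds through the aryl trimethylsilyl ether under buffered, non-protic conditions, the C2 carbinol is masked in the flask as its trimethylsilyl ether so that it cannot ionise, and mild aqueous acid then hydrolyses both trimethylsilyl ethers while the TBS ether, the benzyl ethers and the ester should remain.

Step 14
Reactants: 22 2,3-bis(benzyloxy)-5-{(1S,2S)-3-[2,4-bis(benzyloxy)-6-hydroxyphenyl]-2-[(tert-butyldimethylsilyl)oxy]-1-hydroxypropyl}phenyl 3,4,5-tris(benzyloxy)benzoate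
Product: 23 2,3-bis(benzyloxy)-5-{(2R,3S)-5,7-bis(benzyloxy)-3-[(tert-butyldimethylsilyl)oxy]-3,4-dihydro-2H-chromen-2-yl}phenyl 3,4,5-tris(benzyloxy)benzoate
Conditions: PPh3, DIAD, THF, 0 °C → rt
Reagents that add atoms: none
Why: In this intramolecular Mitsunobu etherification (6-exo-tet) the phenol O1–H is the acidic pronucleophile and displaces the oxyphosphonium-activated C2 oxygen by SN2 with inversion, turning (2S) into (2R) and thereby giving the 2,3-trans ring C.

Step 15
Reactants: 23 2,3-bis(benzyloxy)-5-{(2R,3S)-5,7-bis(benzyloxy)-3-[(tert-butyldimethylsilyl)oxy]-3,4-dihydro-2H-chromen-2-yl}phenyl 3,4,5-tris(benzyloxy)benzoate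
Product: 24 2,3-bis(benzyloxy)-5-[(2R,3S)-5,7-bis(benzyloxy)-3-hydroxy-3,4-dihydro-2H-chromen-2-yl]phenyl 3,4,5-tris(benzyloxy)benzoate
Conditions: HF·pyridine, pyridine/THF, 0 °C → rt
Reagents that add atoms: none
Why: Fluoride-mediated desilylation under the slightly acidic HF·pyridine conditions removes the secondary TBS ether without the basic conditions that could cleave or shift the aryl ester.

Step 16
Reactants: 24 2,3-bis(benzyloxy)-5-[(2R,3S)-5,7-bis(benzyloxy)-3-hydroxy-3,4-dihydro-2H-chromen-2-yl]phenyl 3,4,5-tris(benzyloxy)benzoate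
Product: 25 (2R,3S)-gallocatechin 3′-O-gallate [2,3-dihydroxy-5-[(2R,3S)-3,5,7-trihydroxy-3,4-dihydro-2H-chromen-2-yl]phenyl 3,4,5-trihydroxybenzoate]
Conditions: H2 (1 atm), Pd(OH)2/C, THF/MeOH, rt
Reagents that add atoms: none
Why: Palladium-catalysed hydrogenolysis under neutral conditions should cleave all seven benzyl ethers to toluene and leave the aryl ester, the benzylic C2–O1 ether of ring C and both stereocenters untouched, as is usual for catechin gallates.

Compound list
1 | dimethyl diglycolate | COC(=O)COCC(=O)OC | starting material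
2 | dimethyl oxalate | COC(=O)C(=O)OC | starting material
3 | dimethyl 3,4-dihydroxyfuran-2,5-dicarboxylate | COC(=O)c1oc(C(=O)OC)c(O)c1O | intermediate
4 | dimethyl 3,4-bis(benzyloxy)furan-2,5-dicarboxylate | COC(=O)c1oc(C(=O)OC)c(OCc2ccccc2)c1OCc1ccccc1 | intermediate
5 | 3,4-bis(benzyloxy)furan-2,5-dicarboxylic acid | OC(=O)c1oc(C(=O)O)c(OCc2ccccc2)c1OCc1ccccc1 | intermediate
6 | 3,4-bis(benzyloxy)furan | c1occ(OCc2ccccc2)c1OCc1ccccc1 | intermediate
7 | 3,5-bis(benzyloxy)phenol | Oc1cc(OCc2ccccc2)cc(OCc2ccccc2)c1 | starting material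
8 | 1,3-bis(benzyloxy)-5-(methoxymethoxy)benzene | COCOc1cc(OCc2ccccc2)cc(OCc2ccccc2)c1 | intermediate
9 | methyl (S)-glycidate | COC(=O)[C@@H]1CO1 | starting material
10 | [2,4-bis(benzyloxy)-6-(methoxymethoxy)phenyl]lithium | [Li]c1c(OCOC)cc(OCc2ccccc2)cc1OCc1ccccc1 | intermediate (not isolated)
11 | [2,4-bis(benzyloxy)-6-(methoxymethoxy)phenyl]magnesium bromide | Br[Mg]c1c(OCOC)cc(OCc2ccccc2)cc1OCc1ccccc1 | intermediate (not isolated)
12 | methyl (2S)-3-[2,4-bis(benzyloxy)-6-(methoxymethoxy)phenyl]-2-hydroxypropanoate | COCOc1cc(OCc2ccccc2)cc(OCc2ccccc2)c1C[C@@H](C(=O)OC)O | intermediate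
13 | methyl (2S)-3-[2,4-bis(benzyloxy)-6-(methoxymethoxy)phenyl]-2-[(tert-butyldimethylsilyl)oxy]propanoate | COCOc1cc(OCc2ccccc2)cc(OCc2ccccc2)c1C[C@@H](C(=O)OC)O[Si](C)(C)C(C)(C)C | intermediate
14 | (2S)-3-[2,4-bis(benzyloxy)-6-(methoxymethoxy)phenyl]-2-[(tert-butyldimethylsilyl)oxy]-N-methoxy-N-methylpropanamide | COCOc1cc(OCc2ccccc2)cc(OCc2ccccc2)c1C[C@@H](C(=O)N(C)OC)O[Si](C)(C)C(C)(C)C | intermediate
15 | (4S)-5-[2,4-bis(benzyloxy)-6-(methoxymethoxy)phenyl]-4-[(tert-butyldimethylsilyl)oxy]pent-1-yn-3-one (the (S)-ynone) | COCOc1cc(OCc2ccccc2)cc(OCc2ccccc2)c1C[C@@H](C(=O)C#C)O[Si](C)(C)C(C)(C)C | intermediate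
16 | (2S)-3-[2,4-bis(benzyloxy)-6-(methoxymethoxy)phenyl]-1-[5,6-bis(benzyloxy)-7-oxabicyclo[2.2.1]hepta-2,5-dien-2-yl]-2-[(tert-butyldimethylsilyl)oxy]propan-1-one (both bridgehead configurations) | COCOc1cc(OCc2ccccc2)cc(OCc2ccccc2)c1C[C@@H](C(=O)C1=CC2OC1C(OCc1ccccc1)=C2OCc1ccccc1)O[Si](C)(C)C(C)(C)C | intermediate (not isolated)
17 | (2S)-3-[2,4-bis(benzyloxy)-6-(methoxymethoxy)phenyl]-1-[3,4-bis(benzyloxy)-5-hydroxyphenyl]-2-[(tert-butyldimethylsilyl)oxy]propan-1-one | COCOc1cc(OCc2ccccc2)cc(OCc2ccccc2)c1C[C@@H](C(=O)c1cc(O)c(OCc2ccccc2)c(OCc2ccccc2)c1)O[Si](C)(C)C(C)(C)C | intermediate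
18 | 3,4,5-tris(benzyloxy)benzoic acid | OC(=O)c1cc(OCc2ccccc2)c(OCc2ccccc2)c(OCc2ccccc2)c1 | starting material
19 | 2,3-bis(benzyloxy)-5-{(2S)-3-[2,4-bis(benzyloxy)-6-(methoxymethoxy)phenyl]-2-[(tert-butyldimethylsilyl)oxy]propanoyl}phenyl 3,4,5-tris(benzyloxy)benzoate | COCOc1cc(OCc2ccccc2)cc(OCc2ccccc2)c1C[C@@H](C(=O)c1cc(OC(=O)c2cc(OCc3ccccc3)c(OCc3ccccc3)c(OCc3ccccc3)c2)c(OCc2ccccc2)c(OCc2ccccc2)c1)O[Si](C)(C)C(C)(C)C | intermediate
20 | 2,3-bis(benzyloxy)-5-{(1S,2S)-3-[2,4-bis(benzyloxy)-6-(methoxymethoxy)phenyl]-2-[(tert-butyldimethylsilyl)oxy]-1-hydroxypropyl}phenyl 3,4,5-tris(benzyloxy)benzoate | COCOc1cc(OCc2ccccc2)cc(OCc2ccccc2)c1C[C@@H]([C@@H](O)c1cc(OC(=O)c2cc(OCc3ccccc3)c(OCc3ccccc3)c(OCc3ccccc3)c2)c(OCc2ccccc2)c(OCc2ccccc2)c1)O[Si](C)(C)C(C)(C)C | intermediate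
21 | 2,3-bis(benzyloxy)-5-{(1S,2S)-3-[2,4-bis(benzyloxy)-6-(trimethylsilyloxy)phenyl]-2-[(tert-butyldimethylsilyl)oxy]-1-(trimethylsilyloxy)propyl}phenyl 3,4,5-tris(benzyloxy)benzoate | C[Si](C)(C)Oc1cc(OCc2ccccc2)cc(OCc2ccccc2)c1C[C@@H]([C@@H](O[Si](C)(C)C)c1cc(OC(=O)c2cc(OCc3ccccc3)c(OCc3ccccc3)c(OCc3ccccc3)c2)c(OCc2ccccc2)c(OCc2ccccc2)c1)O[Si](C)(C)C(C)(C)C | intermediate (not isolated)
22 | 2,3-bis(benzyloxy)-5-{(1S,2S)-3-[2,4-bis(benzyloxy)-6-hydroxyphenyl]-2-[(tert-butyldimethylsilyl)oxy]-1-hydroxypropyl}phenyl 3,4,5-tris(benzyloxy)benzoate | Oc1cc(OCc2ccccc2)cc(OCc2ccccc2)c1C[C@@H]([C@@H](O)c1cc(OC(=O)c2cc(OCc3ccccc3)c(OCc3ccccc3)c(OCc3ccccc3)c2)c(OCc2ccccc2)c(OCc2ccccc2)c1)O[Si](C)(C)C(C)(C)C | intermediate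
23 | 2,3-bis(benzyloxy)-5-{(2R,3S)-5,7-bis(benzyloxy)-3-[(tert-butyldimethylsilyl)oxy]-3,4-dihydro-2H-chromen-2-yl}phenyl 3,4,5-tris(benzyloxy)benzoate | O=C(Oc1cc([C@H]2Oc3cc(OCc4ccccc4)cc(OCc4ccccc4)c3C[C@@H]2O[Si](C)(C)C(C)(C)C)cc(OCc2ccccc2)c1OCc1ccccc1)c1cc(OCc2ccccc2)c(OCc2ccccc2)c(OCc2ccccc2)c1 | intermediate
24 | 2,3-bis(benzyloxy)-5-[(2R,3S)-5,7-bis(benzyloxy)-3-hydroxy-3,4-dihydro-2H-chromen-2-yl]phenyl 3,4,5-tris(benzyloxy)benzoate | O=C(Oc1cc([C@H]2Oc3cc(OCc4ccccc4)cc(OCc4ccccc4)c3C[C@@H]2O)cc(OCc2ccccc2)c1OCc1ccccc1)c1cc(OCc2ccccc2)c(OCc2ccccc2)c(OCc2ccccc2)c1 | intermediate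
25 | (2R,3S)-gallocatechin 3′-O-gallate | O=C(Oc1cc([C@H]2Oc3cc(O)cc(O)c3C[C@@H]2O)cc(O)c1O)c1cc(O)c(O)c(O)c1 | target

Total step count: 16.
Longest linear sequence: 12 steps (steps 5 to 16, from 7 to 25); the furan branch (steps 1 to 4) joins at step 10.

Steps most likely to fail

Step 10 (cycloaddition and bridge opening). The cycloaddition may be slow or revert at the temperature the furan tolerates, the furan may add to the ynone as a carbon nucleophile instead of as a diene, the bridge may open toward the ortho-hydroxy isomer, or the aromatic acetal may be lost during the acid treatment. The fallback joins a preformed, already differentiated ring B by acyl substitution; it sets out from Weinreb amide 14 and comes back at 17. Commercial 5-bromo-2,3-dihydroxybenzaldehyde would be benzylated twice (BnBr, K2CO3, DMF) to 5-bromo-2,3-bis(benzyloxy)benzaldehyde F1. Baeyer–Villiger oxidation with mCPBA would give 5-bromo-2,3-bis(benzyloxy)phenyl formate F2 (not isolated), and methanolysis (K2CO3, MeOH) would give 5-bromo-2,3-bis(benzyloxy)phenol F3. Silylation (TBSCl, imidazole) would give [5-bromo-2,3-bis(benzyloxy)phenoxy](tert-butyl)dimethylsilane F4. Bromine–lithium exchange (n-BuLi, THF, −78 °C) would give {3,4-bis(benzyloxy)-5-[(tert-butyldimethylsilyl)oxy]phenyl}lithium F5 (not isolated), which should add once to 14 to give the O3′-silylated aryl ketone F6. KHF2 in MeOH at rt should then cleave only the phenolic silyl ether and deliver 17.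

Step 14 (Mitsunobu closure of ring C). The activated benzylic C2–O bond may ionise before the phenol attacks, so that the invertive course is lost, the displacement next to the bulky silyl ether may be slow, or elimination may compete. The fallback is the acid-promoted orthoester cyclisation known for catechins; it sets out from 22 and comes back at 24, bypassing steps 14 and 15. HF·pyridine would remove the TBS group to give the phenol syn-diol F7. Triethyl orthoformate with catalytic PPTS in 1,2-dichloroethane at rt would convert the diol into the cyclic 2-ethoxy-1,3-dioxolane F8 (not isolated). Warming to 60 °C should ionise the orthoester so that O1 attacks C2 with inversion and gives the 2,3-trans flavan 3-O-formate F9. Brief methanolysis (KHCO3, MeOH, 0 °C) of the far more labile formate should give 24.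

Step 13 (MOM removal). Ionisation at the benzylic C2 center or loss of the C3 silyl ether may compete with the Lewis-acidic acetal cleavage, or the transient silyl ethers may hydrolyse incompletely. The fallback removes the acetal before the ionisable carbinol exists; it sets out from 19 and comes back at 22. TMSOTf and 2,2′-bipyridyl would convert 19 into the aryl trimethylsilyl ether ketone F10 (not isolated), and water would hydrolyse it to the phenol ketone F11, which may rest partly as its cyclic hemiketal. Reduction with LiBH(s-Bu)3 at −78 °C, with one extra equivalent for the phenol, should then give 22 under the same Felkin–Anh control.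

Further compounds
F1 | step 10 | 5-bromo-2,3-bis(benzyloxy)benzaldehyde | O=Cc1cc(Br)cc(OCc2ccccc2)c1OCc1ccccc1
F2 | step 10 | 5-bromo-2,3-bis(benzyloxy)phenyl formate | O=COc1cc(Br)cc(OCc2ccccc2)c1OCc1ccccc1
F3 | step 10 | 5-bromo-2,3-bis(benzyloxy)phenol | Oc1cc(Br)cc(OCc2ccccc2)c1OCc1ccccc1
F4 | step 10 | [5-bromo-2,3-bis(benzyloxy)phenoxy](tert-butyl)dimethylsilane | CC(C)(C)[Si](C)(C)Oc1cc(Br)cc(OCc2ccccc2)c1OCc1ccccc1
F5 | step 10 | {3,4-bis(benzyloxy)-5-[(tert-butyldimethylsilyl)oxy]phenyl}lithium | [Li]c1cc(O[Si](C)(C)C(C)(C)C)c(OCc2ccccc2)c(OCc2ccccc2)c1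
F6 | step 10 | (2S)-3-[2,4-bis(benzyloxy)-6-(methoxymethoxy)phenyl]-1-{3,4-bis(benzyloxy)-5-[(tert-butyldimethylsilyl)oxy]phenyl}-2-[(tert-butyldimethylsilyl)oxy]propan-1-one | COCOc1cc(OCc2ccccc2)cc(OCc2ccccc2)c1C[C@@H](C(=O)c1cc(O[Si](C)(C)C(C)(C)C)c(OCc2ccccc2)c(OCc2ccccc2)c1)O[Si](C)(C)C(C)(C)C
F7 | step 14 | 2,3-bis(benzyloxy)-5-{(1S,2S)-3-[2,4-bis(benzyloxy)-6-hydroxyphenyl]-1,2-dihydroxypropyl}phenyl 3,4,5-tris(benzyloxy)benzoate | Oc1cc(OCc2ccccc2)cc(OCc2ccccc2)c1C[C@@H]([C@@H](O)c1cc(OC(=O)c2cc(OCc3ccccc3)c(OCc3ccccc3)c(OCc3ccccc3)c2)c(OCc2ccccc2)c(OCc2ccccc2)c1)O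
F8 | step 14 | 2,3-bis(benzyloxy)-5-{(4S,5S)-5-[2,4-bis(benzyloxy)-6-hydroxybenzyl]-2-ethoxy-1,3-dioxolan-4-yl}phenyl 3,4,5-tris(benzyloxy)benzoate | Oc1cc(OCc2ccccc2)cc(OCc2ccccc2)c1C[C@@H]1OC(OCC)O[C@H]1c1cc(OC(=O)c2cc(OCc3ccccc3)c(OCc3ccccc3)c(OCc3ccccc3)c2)c(OCc2ccccc2)c(OCc2ccccc2)c1
F9 | step 14 | 2,3-bis(benzyloxy)-5-[(2R,3S)-5,7-bis(benzyloxy)-3-(formyloxy)-3,4-dihydro-2H-chromen-2-yl]phenyl 3,4,5-tris(benzyloxy)benzoate | O=C(Oc1cc([C@H]2Oc3cc(OCc4ccccc4)cc(OCc4ccccc4)c3C[C@@H]2OC=O)cc(OCc2ccccc2)c1OCc1ccccc1)c1cc(OCc2ccccc2)c(OCc2ccccc2)c(OCc2ccccc2)c1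
F10 | step 13 | 2,3-bis(benzyloxy)-5-{(2S)-3-[2,4-bis(benzyloxy)-6-(trimethylsilyloxy)phenyl]-2-[(tert-butyldimethylsilyl)oxy]propanoyl}phenyl 3,4,5-tris(benzyloxy)benzoate | C[Si](C)(C)Oc1cc(OCc2ccccc2)cc(OCc2ccccc2)c1C[C@@H](C(=O)c1cc(OC(=O)c2cc(OCc3ccccc3)c(OCc3ccccc3)c(OCc3ccccc3)c2)c(OCc2ccccc2)c(OCc2ccccc2)c1)O[Si](C)(C)C(C)(C)C
F11 | step 13 | 2,3-bis(benzyloxy)-5-{(2S)-3-[2,4-bis(benzyloxy)-6-hydroxyphenyl]-2-[(tert-butyldimethylsilyl)oxy]propanoyl}phenyl 3,4,5-tris(benzyloxy)benzoate | Oc1cc(OCc2ccccc2)cc(OCc2ccccc2)c1C[C@@H](C(=O)c1cc(OC(=O)c2cc(OCc3ccccc3)c(OCc3ccccc3)c(OCc3ccccc3)c2)c(OCc2ccccc2)c(OCc2ccccc2)c1)O[Si](C)(C)C(C)(C)C
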